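## Analysis of the target

Numbering used here: cyclohexane C1 (spiro epoxide carbon), C2 (methyl and 3-furoyl), C3 and C4 (methylenes), C5 (CH with the 1-hydroxyethyl group), C6 (methyl and the enoyl chain); "epoxide CH" is the glycidate carbon that carries CO2Me.

- The target 32 is a cyclohexane whose C1 is the spiro carbon of a methyl glycidate and whose C2 and C6 are quaternary. C6 carries a cross-conjugated enone that ends in a 6,6-dimethyl-5-ylidene-5,6-dihydropyran-2-one.
- It has six stereocentres: C1 (R), C2 (R), C5 (S), C6 (R), the epoxide CH (S) and the carbinol carbon (R). The exocyclic alkene is E.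
- The furoyl group on C2, the hydroxyethyl group on C5, the methyl on C6 and the epoxide oxygen lie on one face of the ring. The C2 methyl, the C6 acyl group and the epoxide carbon lie on the other. The ester is cis to C2 across the epoxide.
- Sensitive groups: the 3-acylfuran (acid, oxidants), the glycidate (acid, nucleophiles), the dienone lactone (a Michael acceptor, labile to base), and the free secondary alcohol, which could lactonise or form a hemiketal.
- The hard part is the run C6–C1–C2 of three fully substituted carbons. Any C1 ketone precursor is flanked by two quaternary centres, and the 1,4-cis relation between C2 and C5 has no neighbouring centre to enforce it.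
- The strategy rests on one feature. The C1 oxygen, the C2 methyl and the two-carbon branch on C5 are the carbonyl, the vinylic methyl and the isopropenyl group of (S)-carvone. The furoyl carbon on C2 and the carbinol carbon on C5 are cis-1,4, so they can be the two carbons of one bridge of a bicyclo[2.2.2]octene that is cut later.

## Retrosynthetic reasoning

**32 from 31.** The lactone carbonyl is taken back to an allylic lactol. The lactone is the strongest Michael acceptor in the molecule, so it is made in the last step, by an oxidation that leaves the unactivated C5 carbinol alone.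

**31 from 30 from 29.** The two silyl groups are removed last. The exocyclic C=C is cut back to a tertiary β-hydroxy ketone 29. Dehydration can only run toward the ketone α-carbon, and the E isomer (acyl away from the gem-dimethyl carbon) is the stable one.

**29 from 24 and 27.** The bond between the enone α-carbon and the pyran ring carbon is cut. A stabilised phosphonate carbanion would add to this hindered, conjugated ketone at the β-position or not at all. A kinetic lithium enolate of the methyl ketone 24 is small and hard and should add at the carbonyl of 27. Fragment 27 comes from 25 by oxidative ring expansion to 26 and silylation of the lactol.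

**24 from 23 from 22.** The acetyl group on C6 and the furoyl group on C2 are taken back to triethylsilyl-protected carbinols. While C1 is still a ketone, a carbonyl on either neighbour would invite retro-Claisen or retro-aldol cleavage and would compete as an electrophile. Both are therefore unmasked only after the epoxide is in place, in one deprotection and one oxidation.

**22 from 20.** The C1–CH and CH–O bonds of the glycidate are cut in the Darzens sense. This is done on the monocyclic ketone 20 and not on a bicyclic precursor. In the bicycle a nucleophile would enter from the face of the alkene bridge and put the oxygen on the wrong face. In the chair of 20 the axial C2 and C6 substituents block one face and the enolate should add from the other.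

**20 from 19 from 18.** The carbinol centre is taken back to the methyl ketone. The reduction is catalyst-controlled and the Felkin–Anh preference of C5 points the same way.

**18 from 17 from 13 and 14.** The bond between the C2 carbinol carbon and furan C3 is cut. The forward step has to pick the aldehyde of 13 over its two ketones, which an aryltitanium reagent does.

**13 from 11.** The formyl carbon on C2 and the acetyl carbon on C5 are rejoined as the two ends of a C=C. This is the step that pays for the strategy: ozonolysis of the bridge of 11 returns both groups cis-1,4 without any reagent control.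

**11 from 9 from 8 from 6.** The two C–C bonds at the quaternary C6 (C3 of the bicycle) are cut. The two-carbon branch is put in first by aldol addition and the methyl group last, because the second electrophile should enter from the face of the alkene bridge, where the target has its methyl.

**6 from 5 from 4.** The trisubstituted alkene in the bridge is traced back to the exocyclic methylidene of 4, and the saturated bridge to the ring alkene of 4. Isomerising first makes the two alkenes differ in substitution, so that hydrogenation can tell them apart.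

**4 from 2.** The bond between the methyl-bearing bridgehead and the bridge CH2 (C2 to the future acyl carbon) is cut. Cutting here returns a carvone that carries the nucleophile (its extended enolate) and the electrophile (an allylic chloride) on the same ring. The quaternary centre then follows from the carvone stereocentre.

**2 from 1.** The allylic chloride is removed. The forward step is an ene-type chlorination of the isopropenyl group of carvone.

## Alternatives that were turned down

**Alternative 1:** The ring bond C1–C2 is cut.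
- Forward key step: the open-chain methyl 3-[(1R)-1-(tert-butyldimethylsilyloxy)ethyl]-2-[3-(4-methoxybenzyloxy)prop-1-yn-1-yl]-2,6-dimethyl-7-(triisopropylsilyloxy)hept-6-enoate A1 would be treated with Ph3PAuCl/AgNTf2. Monovalent gold activates the alkyne, the enol ether carbon attacks anti to gold in a 6-exo-dig closure, and the cyclohexane A2 results. A2 has C2 as a quaternary aldehyde and C1 as an exocyclic alkene with its CH2OPMB group on the C2 side.
- For it: C1 never exists as a ketone between two quaternary carbons. The glycidate carbon is already attached with defined alkene geometry, so epoxidation and oxidation of the ether would finish the glycidate. On this point it is stronger than the chosen route, which must force a Darzens reaction onto a hindered ketone.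
- Against it: the C2 configuration depends on which face of a trisubstituted enol ether reacts in a flexible chain. Only C5 and C6 steer it, through a chair-like transition state, and the enol ether geometry is a further variable. A1 must already hold C5, the carbinol carbon and a propargylic quaternary C6 in enantiopure form, which costs separate asymmetric steps before the key step.
- Comparison: the chosen route gets C2 and C5 from one chiral-pool centre by geometry and accepts the harder C1 chemistry in return. Step counts should be similar.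

**Alternative 2:** The bonds C1–C2 and C5–C6 are cut together.
- Forward key step: the diene 2-(tert-butyldimethylsilyloxy)-1,3-dimethylcyclohexa-1,3-diene A3 and the allenoate A4 (chiral lactone ester of 2-methylbuta-2,3-dienoic acid) would combine under Me2AlCl to the bicyclo[2.2.2]octene A5. Its silyl enol ether bridge ties the future C2 acyl carbon to the C5 branch carbon, which is the bridge idea of the chosen route, built by cycloaddition.
- For it: one step makes the ring, C5 and both quaternary carbons C2 and C6, with the C6 ester in place. The chosen route spends three steps on C6 alone, so this alternative is clearly stronger in step economy up to the core.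
- Against it: the C6 configuration depends on the endo/exo choice between a methyl and an ester on the same dienophile carbon, which is a weak bias. The absolute configuration rests on an auxiliary and not on the chiral pool. In A5 C1 is a methylidene between two quaternary carbons, and the glycidate needs a carboxyl carbon attached to that CH2, which is harder than adding a two-carbon enolate to a ketone.
- Comparison: the chosen route is longer but each stereocentre has a clear origin and C1 stays a ketone, the function a Darzens reaction needs.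

**Alternative 3:** The bond C5–C6 is cut.
- Forward key step: the epoxy keto ester methyl 2-methyl-6-[(2S,3R)-3-methyloxiran-2-yl]-3-oxohexanoate A6 would be treated with Mg(ClO4)2 and Et3N. The chelated enolate opens the epoxide at the nearer carbon with inversion and gives the cyclohexanone A7.
- For it: C5, C6 and the carbinol centre arise in one stereospecific step from an enantiopure epoxide. This fixes the carbinol configuration more firmly than the late reduction of the chosen route, and the ring is reached quickly.
- Against it: in A7 C2 is still a methylene. The methyl and the furoyl group must be added there afterwards, and nothing enforces their orientation relative to C5 and C6, which lie across the carbonyl. The closure itself makes a quaternary carbon by SN2 attack at a secondary epoxide carbon and competes with O-alkylation and with opening at the far carbon.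
- Comparison: the chosen route sets the C2/C5 relation, the one Alternative 3 leaves open, by geometric necessity.

Key step: step 2

Remark on the chemistry: carbons that end as carbonyl carbons of 32 (the silyloxyethyl carbon on C6, the furyl carbinol carbon and the acetal carbon of the pyran unit) are carried as mixtures of epimers and are drawn without configuration; all other centres are single.

## Route

Step 1
Reactants: 1 (S)-(+)-carvone
Product: 2 (5S)-5-(3-chloroprop-1-en-2-yl)-2-methylcyclohex-2-en-1-one
Conditions: Ca(OCl)2, CO2 (dry ice), CH2Cl2/H2O, 0 °C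
Reagents that add atoms: calcium hypochlorite, [Ca+2].[O-]Cl.[O-]Cl
Why: Ene-type allylic chlorination by hypochlorous acid formed in the flask; the electron-rich 1,1-disubstituted alkene reacts, the double bond shifts and the electron-poor enone alkene and the stereocentre are untouched.

Step 2
Reactants: 2 (5S)-5-(3-chloroprop-1-en-2-yl)-2-methylcyclohex-2-en-1-one
Product: 4 (1R,4R)-1-methyl-8-methylidenebicyclo[2.2.2]oct-5-en-2-one, via potassium dienolate 3 (not isolated)
Conditions: KOt-Bu, t-BuOH/THF, high dilution, rt
Reagents that add atoms: none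
Why: The alkoxide deprotonates 2 reversibly at C6 and at C4; the C4-derived linear dienolate 3 carries charge on O, C2 and C4, and only C2 can reach the allylic chloride, so the equilibrating mixture drains through one channel. The C2–CH2 bond forms by intramolecular SN2 displacement (attack at the other allyl terminus would give the same product), which closes the ring C2–CH2–C(=CH2)–C5–C4=C3 in the 6-exo-tet mode and completes the bicyclo[2.2.2]oct-5-en-2-one. The closest known reaction type is the intramolecular α-alkylation of extended enolates of halogenated carvones to bridged β,γ-unsaturated ketones. The one new stereocentre, the methyl-bearing bridgehead (C2 of the target), is controlled by the C5 centre of carvone: the tether can reach C2 only on the ring face it occupies, so the configuration follows from geometry and not from a reagent. The step needs α-carbon alkylation over γ-carbon, α′-carbon and oxygen alkylation; γ and α′ attack would make cyclobutanes and O-attack a bridgehead enol ether, all far higher in strain than the boat-like six-membered transition state. Dilution keeps intermolecular alkylation down.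

Step 3
Reactants: 4 (1R,4R)-1-methyl-8-methylidenebicyclo[2.2.2]oct-5-en-2-one
Product: 5 (1S,4R)-1,5-dimethylbicyclo[2.2.2]octa-5,7-dien-2-one
Conditions: RhCl3·3H2O (cat.), EtOH, 50 °C
Reagents that add atoms: none
Why: Rhodium hydride addition and β-hydride elimination move the exocyclic alkene into the bridge, to the more substituted position; the bridgeheads stop further migration. The temperature is kept low because bicyclo[2.2.2]octadienones can lose ketene on heating.

Step 4
Reactants: 5 (1S,4R)-1,5-dimethylbicyclo[2.2.2]octa-5,7-dien-2-one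
Product: 6 (1S,4S)-1,5-dimethylbicyclo[2.2.2]oct-5-en-2-one
Conditions: H2 (1 atm), RhCl(PPh3)3 (cat.), benzene, rt
Reagents that add atoms: none
Why: Homogeneous hydrogenation with RhCl(PPh3)3 reduces the cis-disubstituted alkene much faster than the trisubstituted one and leaves the ketone alone; no stereocentre is formed.

Step 5
Reactants: 6 (1S,4S)-1,5-dimethylbicyclo[2.2.2]oct-5-en-2-one
Product: 8 (1S,4S)-3-(1-hydroxyethyl)-1,5-dimethylbicyclo[2.2.2]oct-5-en-2-one (epimers at C3 and at the carbinol carbon), via lithium enolate 7 (not isolated)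
Conditions: LiN(i-Pr)2, THF, −78 °C; CH3CHO; AcOH quench at −78 °C
Reagents that add atoms: acetaldehyde, CC=O
Why: Aldol addition; C3 is the only enolisable position. The epimers do not matter, because C3 becomes quaternary in step 7 and the carbinol carbon is oxidised in step 15.

Step 6
Reactants: 8 (1S,4S)-3-(1-hydroxyethyl)-1,5-dimethylbicyclo[2.2.2]oct-5-en-2-one
Product: 9 (1S,4S)-1,5-dimethyl-3-[1-(triethylsilyloxy)ethyl]bicyclo[2.2.2]oct-5-en-2-one (epimers)
Conditions: Et3SiCl, imidazole, DMF, 0 °C → rt
Reagents that add atoms: chlorotriethylsilane, CC[Si](Cl)(CC)CC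
Why: Silylation stops retro-aldol cleavage and masks the future acetyl group as an ether that can be removed selectively later.

Step 7
Reactants: 9 (1S,4S)-1,5-dimethyl-3-[1-(triethylsilyloxy)ethyl]bicyclo[2.2.2]oct-5-en-2-one
Product: 11 (1S,3S,4R)-1,3,5-trimethyl-3-[1-(triethylsilyloxy)ethyl]bicyclo[2.2.2]oct-5-en-2-one (epimers at the silyloxyethyl carbon), via lithium enolate 10 (not isolated)
Conditions: LiN(i-Pr)2, THF, −78 °C; MeI, DMPU, −78 → −20 °C
Reagents that add atoms: iodomethane, CI
Why: Enolate alkylation at C3. Methyl iodide should approach from the face of the C5=C6 alkene bridge, whose sp2 carbons have no inward-pointing hydrogen, and not from the face of the C7–C8 ethano bridge. This puts methyl syn to the alkene bridge and the silyloxyethyl branch syn to the ethano bridge, which is the C6 configuration of the target.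

Step 8
Reactants: 11 (1S,3S,4R)-1,3,5-trimethyl-3-[1-(triethylsilyloxy)ethyl]bicyclo[2.2.2]oct-5-en-2-one
Product: 13 (1S,3S,4S)-4-acetyl-1,3-dimethyl-2-oxo-3-[1-(triethylsilyloxy)ethyl]cyclohexane-1-carbaldehyde, via ozonide 12 (not isolated)
Conditions: O3, CH2Cl2, −78 °C; PPh3, −78 °C → rt
Reagents that add atoms: ozone, [O-][O+]=O
Why: Ozonolysis of the only C=C with reductive work-up. The bridge carbons become a formyl group on C2 and an acetyl group on C5 of the target ring; they are cis-1,4 because they were one bridge.

Step 9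
Reactants: 13 (1S,3S,4S)-4-acetyl-1,3-dimethyl-2-oxo-3-[1-(triethylsilyloxy)ethyl]cyclohexane-1-carbaldehyde; 14 3-bromofuran
Product: 17 (2S,3S,6S)-3-acetyl-6-[furan-3-yl(hydroxy)methyl]-2,6-dimethyl-2-[1-(triethylsilyloxy)ethyl]cyclohexan-1-one (epimers at the furyl carbinol carbon), via furan-3-yllithium 15 (not isolated), via triisopropoxy(furan-3-yl)titanium 16 (not isolated)
Conditions: 14, n-BuLi, THF, −78 °C; ClTi(Oi-Pr)3, −78 °C; then 13, −78 → 0 °C
Reagents that add atoms: none
Why: Bromine–lithium exchange at −78 °C (cold, to avoid isomerisation to the 2-furyl anion), then transmetalation. Aryltitanium triisopropoxides are weakly basic and add to aldehydes far faster than to ketones, so the methyl ketone and the hindered ring ketone should remain.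

Step 10
Reactants: 17 (2S,3S,6S)-3-acetyl-6-[furan-3-yl(hydroxy)methyl]-2,6-dimethyl-2-[1-(triethylsilyloxy)ethyl]cyclohexan-1-one
Product: 18 (2S,3S,6S)-3-acetyl-6-[furan-3-yl(triethylsilyloxy)methyl]-2,6-dimethyl-2-[1-(triethylsilyloxy)ethyl]cyclohexan-1-one
Conditions: Et3SiOTf, 2,6-lutidine, CH2Cl2, −78 → 0 °C
Reagents that add atoms: triethylsilyl trifluoromethanesulfonate, CC[Si](CC)(CC)OS(=O)(=O)C(F)(F)F
Why: Silylation of a hindered secondary alcohol with the triflate. It stops retro-aldol loss of the furyl unit and keeps C2 free of a carbonyl until the epoxide is made.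

Step 11
Reactants: 18 (2S,3S,6S)-3-acetyl-6-[furan-3-yl(triethylsilyloxy)methyl]-2,6-dimethyl-2-[1-(triethylsilyloxy)ethyl]cyclohexan-1-one
Product: 19 (2S,3S,6S)-6-[furan-3-yl(triethylsilyloxy)methyl]-3-[(1R)-1-hydroxyethyl]-2,6-dimethyl-2-[1-(triethylsilyloxy)ethyl]cyclohexan-1-one
Conditions: (S)-Me-CBS [(S)-1-methyl-3,3-diphenyltetrahydro-1H,3H-pyrrolo[1,2-c][1,3,2]oxazaborole] (cat.), BH3·SMe2, THF, −20 °C
Reagents that add atoms: none
Why: CBS reduction. With methyl as the small group and the ring carbon as the large group, the (S)-catalyst should give the (R)-carbinol, and the Felkin–Anh preference of the C5 centre points the same way (matched case). The ring ketone between two quaternary carbons is too hindered to react.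

Step 12
Reactants: 19 (2S,3S,6S)-6-[furan-3-yl(triethylsilyloxy)methyl]-3-[(1R)-1-hydroxyethyl]-2,6-dimethyl-2-[1-(triethylsilyloxy)ethyl]cyclohexan-1-one
Product: 20 (2S,3S,6S)-3-[(1R)-1-(tert-butyldimethylsilyloxy)ethyl]-6-[furan-3-yl(triethylsilyloxy)methyl]-2,6-dimethyl-2-[1-(triethylsilyloxy)ethyl]cyclohexan-1-one
Conditions: t-BuMe2SiOTf, 2,6-lutidine, CH2Cl2, 0 °C
Reagents that add atoms: tert-butyldimethylsilyl trifluoromethanesulfonate, CC(C)(C)[Si](C)(C)OS(=O)(=O)C(F)(F)F
Why: Silylation with a group more robust than triethylsilyl, so that the other two carbinols can be unmasked selectively in step 14. A free alcohol here would form a hemiketal with the C1 ketone under base.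

Step 13
Reactants: 20 (2S,3S,6S)-3-[(1R)-1-(tert-butyldimethylsilyloxy)ethyl]-6-[furan-3-yl(triethylsilyloxy)methyl]-2,6-dimethyl-2-[1-(triethylsilyloxy)ethyl]cyclohexan-1-one
Product: 22 methyl (2S,3R,4S,5S,8S)-5-[(1R)-1-(tert-butyldimethylsilyloxy)ethyl]-8-[furan-3-yl(triethylsilyloxy)methyl]-4,8-dimethyl-4-[1-(triethylsilyloxy)ethyl]-1-oxaspiro[2.5]octane-2-carboxylate, via sodium chlorohydrin alkoxide 21 (not isolated)
Conditions: ClCH2CO2Me, NaN(SiMe3)2, THF, −78 → 0 °C
Reagents that add atoms: methyl chloroacetate, COC(=O)CCl
Why: Darzens condensation: the enolate of methyl chloroacetate adds to the non-enolisable C1 ketone and alkoxide 21 displaces chloride in a 3-exo-tet closure; with no carbonyl on C2 or C6 the alkoxide cannot fragment. In the chair that keeps the C5 branch equatorial, the C2 furylcarbinol branch and the C6 methyl are axial on one face, so the enolate should add axially on the other face and leave the oxygen on the face of the C6 methyl, as in the target. The aldol step is reversible, and the closure that turns the ester toward C2 (equatorial methyl) rather than toward C6 (equatorial silyloxyethyl branch) should be faster, which gives the required epoxide CH configuration.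

Step 14
Reactants: 22 methyl (2S,3R,4S,5S,8S)-5-[(1R)-1-(tert-butyldimethylsilyloxy)ethyl]-8-[furan-3-yl(triethylsilyloxy)methyl]-4,8-dimethyl-4-[1-(triethylsilyloxy)ethyl]-1-oxaspiro[2.5]octane-2-carboxylate
Product: 23 methyl (2S,3R,4S,5S,8S)-5-[(1R)-1-(tert-butyldimethylsilyloxy)ethyl]-8-[furan-3-yl(hydroxy)methyl]-4-(1-hydroxyethyl)-4,8-dimethyl-1-oxaspiro[2.5]octane-2-carboxylate
Conditions: pyridinium p-toluenesulfonate (cat.), MeOH/CH2Cl2, 0 °C
Reagents that add atoms: none
Why: Acid-catalysed methanolysis removes triethylsilyl ethers much faster than the tert-butyldimethylsilyl ether; the electron-poor glycidate epoxide tolerates this mild acid. The diol is oxidised at once so that the furyl carbinol cannot lactonise onto the glycidate ester.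

Step 15
Reactants: 23 methyl (2S,3R,4S,5S,8S)-5-[(1R)-1-(tert-butyldimethylsilyloxy)ethyl]-8-[furan-3-yl(hydroxy)methyl]-4-(1-hydroxyethyl)-4,8-dimethyl-1-oxaspiro[2.5]octane-2-carboxylate
Product: 24 methyl (2S,3R,4R,5S,8R)-4-acetyl-5-[(1R)-1-(tert-butyldimethylsilyloxy)ethyl]-8-(furan-3-carbonyl)-4,8-dimethyl-1-oxaspiro[2.5]octane-2-carboxylate
Conditions: Dess–Martin periodinane, NaHCO3, CH2Cl2, rt
Reagents that add atoms: none
Why: Dess–Martin oxidation of both hindered secondary alcohols under buffered, near-neutral conditions that spare the furan and the epoxide. Both epimeric centres disappear, which leaves a single compound.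

Step 16
Reactants: 25 2-(furan-2-yl)propan-2-ol
Product: 26 6-hydroxy-2,2-dimethyl-2H-pyran-3(6H)-one (racemic)
Conditions: mCPBA, CH2Cl2, 0 °C
Reagents that add atoms: 3-chloroperbenzoic acid, OOC(=O)c1cccc(Cl)c1
Why: Achmatowicz rearrangement: oxidation of the furan and ring expansion through the tertiary alcohol give the pyranone lactol.

Step 17
Reactants: 26 6-hydroxy-2,2-dimethyl-2H-pyran-3(6H)-one
Product: 27 6-(tert-butyldimethylsilyloxy)-2,2-dimethyl-2H-pyran-3(6H)-one (racemic)
Conditions: t-BuMe2SiCl, imidazole, DMF, 0 °C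
Reagents that add atoms: tert-butylchlorodimethylsilane, CC(C)(C)[Si](C)(C)Cl
Why: Silylation of the lactol removes the acidic proton and stops ring opening under base; the lactone oxidation level is withheld, so the ketone is part of a simple enone and not of an ene-dione.

Step 18
Reactants: 24 methyl (2S,3R,4R,5S,8R)-4-acetyl-5-[(1R)-1-(tert-butyldimethylsilyloxy)ethyl]-8-(furan-3-carbonyl)-4,8-dimethyl-1-oxaspiro[2.5]octane-2-carboxylate; 27 6-(tert-butyldimethylsilyloxy)-2,2-dimethyl-2H-pyran-3(6H)-one
Product: 29 methyl (2S,3R,4R,5S,8R)-4-{2-[6-(tert-butyldimethylsilyloxy)-3-hydroxy-2,2-dimethyl-3,6-dihydro-2H-pyran-3-yl]acetyl}-5-[(1R)-1-(tert-butyldimethylsilyloxy)ethyl]-8-(furan-3-carbonyl)-4,8-dimethyl-1-oxaspiro[2.5]octane-2-carboxylate (epimers at the two pyran centres), via lithium enolate 28 (not isolated)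
Conditions: LiN(i-Pr)2, THF, −78 °C; 27; AcOH quench at −78 °C
Reagents that add atoms: none
Why: Kinetic aldol addition: the acetyl CH3 is the only acidic position next to a ketone, and lithium enolates add to enones at the carbonyl carbon under kinetic control at −78 °C. The cold acidic quench prevents retro-aldol reversal; the acyl group on C6 is trans to the furoyl group on C2, so the enolate cannot reach it.

Step 19
Reactants: 29 the aldol adduct
Product: 30 methyl (2S,3R,4R,5S,8R)-4-{(2E)-2-[6-(tert-butyldimethylsilyloxy)-2,2-dimethyl-2H-pyran-3(6H)-ylidene]acetyl}-5-[(1R)-1-(tert-butyldimethylsilyloxy)ethyl]-8-(furan-3-carbonyl)-4,8-dimethyl-1-oxaspiro[2.5]octane-2-carboxylate (epimers at the acetal carbon)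
Conditions: Martin sulfurane Ph2S[OC(CF3)2Ph]2, CH2Cl2, 0 °C → rt
Reagents that add atoms: none
Why: Dehydration of a tertiary alcohol with Martin sulfurane; the only β-hydrogens are those α to the ketone, so the conjugated dienone is the only product. The E isomer, with the acyl group away from the gem-dimethyl carbon, is the stable one and minor Z isomer should equilibrate to it.

Step 20
Reactants: 30 the bis-silyl dienone
Product: 31 methyl (2S,3R,4R,5S,8R)-8-(furan-3-carbonyl)-4-{(2E)-2-[6-hydroxy-2,2-dimethyl-2H-pyran-3(6H)-ylidene]acetyl}-5-[(1R)-1-hydroxyethyl]-4,8-dimethyl-1-oxaspiro[2.5]octane-2-carboxylate (epimers at the lactol carbon)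
Conditions: HF·pyridine, pyridine, THF, 0 °C → rt
Reagents that add atoms: none
Why: Buffered fluoride cleaves the anomeric and the secondary silyl ether; these conditions avoid the basicity of tetrabutylammonium fluoride, which would endanger the dienone and the glycidate.

Step 21
Reactants: 31 the dienone lactol
Product: 32 methyl (2S,3R,4R,5S,8R)-4-[(2E)-2-(2,2-dimethyl-6-oxo-2H-pyran-3(6H)-ylidene)acetyl]-8-(furan-3-carbonyl)-5-[(1R)-1-hydroxyethyl]-4,8-dimethyl-1-oxaspiro[2.5]octane-2-carboxylate
Conditions: MnO2, CH2Cl2, rt
Reagents that add atoms: none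
Why: MnO2 oxidises the allylic lactol to the unsaturated lactone and does not touch the unactivated secondary alcohol; both lactol epimers converge on the target.

## Compound list

1 | (S)-(+)-carvone, (5S)-2-methyl-5-(prop-1-en-2-yl)cyclohex-2-en-1-one | CC1=CC[C@@H](CC1=O)C(C)=C | starting material
2 | (5S)-5-(3-chloroprop-1-en-2-yl)-2-methylcyclohex-2-en-1-one | CC1=CC[C@@H](CC1=O)C(CCl)=C | intermediate
3 | potassium (5R)-5-(3-chloroprop-1-en-2-yl)-2-methylcyclohexa-1,3-dien-1-olate | [K+].[O-]C1=C(C)C=C[C@@H](C1)C(CCl)=C | intermediate (not isolated)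
4 | (1R,4R)-1-methyl-8-methylidenebicyclo[2.2.2]oct-5-en-2-one | O=C1C[C@@H]2C=C[C@@]1(C)CC2=C | intermediate
5 | (1S,4R)-1,5-dimethylbicyclo[2.2.2]octa-5,7-dien-2-one | O=C1C[C@@H]2C=C[C@@]1(C)C=C2C | intermediate
6 | (1S,4S)-1,5-dimethylbicyclo[2.2.2]oct-5-en-2-one | O=C1C[C@@H]2CC[C@@]1(C)C=C2C | intermediate
7 | lithium (1S,4S)-1,5-dimethylbicyclo[2.2.2]octa-2,5-dien-2-olate | [Li+].[O-]C1=C[C@@H]2CC[C@@]1(C)C=C2C | intermediate (not isolated)
8 | (1S,4S)-3-(1-hydroxyethyl)-1,5-dimethylbicyclo[2.2.2]oct-5-en-2-one, epimers at C3 and the carbinol carbon | O=C1C(C(C)O)[C@@H]2CC[C@@]1(C)C=C2C | intermediate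
9 | (1S,4S)-1,5-dimethyl-3-[1-(triethylsilyloxy)ethyl]bicyclo[2.2.2]oct-5-en-2-one, epimers | O=C1C(C(C)O[Si](CC)(CC)CC)[C@@H]2CC[C@@]1(C)C=C2C | intermediate
10 | lithium (1S,4R)-1,5-dimethyl-3-[1-(triethylsilyloxy)ethyl]bicyclo[2.2.2]octa-2,5-dien-2-olate | [Li+].[O-]C1=C(C(C)O[Si](CC)(CC)CC)[C@@H]2CC[C@@]1(C)C=C2C | intermediate (not isolated)
11 | (1S,3S,4R)-1,3,5-trimethyl-3-[1-(triethylsilyloxy)ethyl]bicyclo[2.2.2]oct-5-en-2-one, epimers at the silyloxyethyl carbon | O=C1[C@](C)(C(C)O[Si](CC)(CC)CC)[C@@H]2CC[C@@]1(C)C=C2C | intermediate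
12 | ozonide (1,2,4-trioxolane across the former C5=C6 bond) of 11 | O=C1[C@](C)(C(C)O[Si](CC)(CC)CC)[C@@H]2CC[C@@]1(C)C3OOC2(C)O3 | intermediate (not isolated)
13 | (1S,3S,4S)-4-acetyl-1,3-dimethyl-2-oxo-3-[1-(triethylsilyloxy)ethyl]cyclohexane-1-carbaldehyde | O=C1[C@](C)(C=O)CC[C@H](C(C)=O)[C@@]1(C)C(C)O[Si](CC)(CC)CC | intermediate
14 | 3-bromofuran | Brc1ccoc1 | starting material
15 | furan-3-yllithium | [Li]c1ccoc1 | intermediate (not isolated)
16 | triisopropoxy(furan-3-yl)titanium | CC(C)O[Ti](OC(C)C)(OC(C)C)c1ccoc1 | intermediate (not isolated)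
17 | (2S,3S,6S)-3-acetyl-6-[furan-3-yl(hydroxy)methyl]-2,6-dimethyl-2-[1-(triethylsilyloxy)ethyl]cyclohexan-1-one, epimers at the furyl carbinol carbon | O=C1[C@](C)(C(O)c2ccoc2)CC[C@H](C(C)=O)[C@@]1(C)C(C)O[Si](CC)(CC)CC | intermediate
18 | (2S,3S,6S)-3-acetyl-6-[furan-3-yl(triethylsilyloxy)methyl]-2,6-dimethyl-2-[1-(triethylsilyloxy)ethyl]cyclohexan-1-one | O=C1[C@](C)(C(O[Si](CC)(CC)CC)c2ccoc2)CC[C@H](C(C)=O)[C@@]1(C)C(C)O[Si](CC)(CC)CC | intermediate
19 | (2S,3S,6S)-6-[furan-3-yl(triethylsilyloxy)methyl]-3-[(1R)-1-hydroxyethyl]-2,6-dimethyl-2-[1-(triethylsilyloxy)ethyl]cyclohexan-1-one | O=C1[C@](C)(C(O[Si](CC)(CC)CC)c2ccoc2)CC[C@H]([C@@H](C)O)[C@@]1(C)C(C)O[Si](CC)(CC)CC | intermediate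
20 | (2S,3S,6S)-3-[(1R)-1-(tert-butyldimethylsilyloxy)ethyl]-6-[furan-3-yl(triethylsilyloxy)methyl]-2,6-dimethyl-2-[1-(triethylsilyloxy)ethyl]cyclohexan-1-one | O=C1[C@](C)(C(O[Si](CC)(CC)CC)c2ccoc2)CC[C@H]([C@@H](C)O[Si](C)(C)C(C)(C)C)[C@@]1(C)C(C)O[Si](CC)(CC)CC | intermediate
21 | sodium alkoxide of the chlorohydrin, methyl 2-chloro-2-(1-oxidocyclohexyl)acetate carrying the substituents of 20, oxygen on the face of the C6 methyl | [Na+].[O-][C@]1([C@@H](Cl)C(=O)OC)[C@](C)(C(O[Si](CC)(CC)CC)c2ccoc2)CC[C@H]([C@@H](C)O[Si](C)(C)C(C)(C)C)[C@@]1(C)C(C)O[Si](CC)(CC)CC | intermediate (not isolated)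
22 | methyl (2S,3R,4S,5S,8S)-5-[(1R)-1-(tert-butyldimethylsilyloxy)ethyl]-8-[furan-3-yl(triethylsilyloxy)methyl]-4,8-dimethyl-4-[1-(triethylsilyloxy)ethyl]-1-oxaspiro[2.5]octane-2-carboxylate | COC(=O)[C@H]1O[C@@]12[C@](C)(C(O[Si](CC)(CC)CC)c3ccoc3)CC[C@H]([C@@H](C)O[Si](C)(C)C(C)(C)C)[C@@]2(C)C(C)O[Si](CC)(CC)CC | intermediate
23 | methyl (2S,3R,4S,5S,8S)-5-[(1R)-1-(tert-butyldimethylsilyloxy)ethyl]-8-[furan-3-yl(hydroxy)methyl]-4-(1-hydroxyethyl)-4,8-dimethyl-1-oxaspiro[2.5]octane-2-carboxylate | COC(=O)[C@H]1O[C@@]12[C@](C)(C(O)c3ccoc3)CC[C@H]([C@@H](C)O[Si](C)(C)C(C)(C)C)[C@@]2(C)C(C)O | intermediate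
24 | methyl (2S,3R,4R,5S,8R)-4-acetyl-5-[(1R)-1-(tert-butyldimethylsilyloxy)ethyl]-8-(furan-3-carbonyl)-4,8-dimethyl-1-oxaspiro[2.5]octane-2-carboxylate | COC(=O)[C@H]1O[C@@]12[C@](C)(C(=O)c3ccoc3)CC[C@H]([C@@H](C)O[Si](C)(C)C(C)(C)C)[C@@]2(C)C(C)=O | intermediate
25 | 2-(furan-2-yl)propan-2-ol | CC(C)(O)c1ccco1 | starting material
26 | 6-hydroxy-2,2-dimethyl-2H-pyran-3(6H)-one, racemic | CC1(C)OC(O)C=CC1=O | intermediate
27 | 6-(tert-butyldimethylsilyloxy)-2,2-dimethyl-2H-pyran-3(6H)-one, racemic | CC1(C)OC(O[Si](C)(C)C(C)(C)C)C=CC1=O | intermediate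
28 | lithium enolate of 24 (enolate of the acetyl group) | [Li+].COC(=O)[C@H]1O[C@@]12[C@](C)(C(=O)c3ccoc3)CC[C@H]([C@@H](C)O[Si](C)(C)C(C)(C)C)[C@@]2(C)C([O-])=C | intermediate (not isolated)
29 | methyl (2S,3R,4R,5S,8R)-4-{2-[6-(tert-butyldimethylsilyloxy)-3-hydroxy-2,2-dimethyl-3,6-dihydro-2H-pyran-3-yl]acetyl}-5-[(1R)-1-(tert-butyldimethylsilyloxy)ethyl]-8-(furan-3-carbonyl)-4,8-dimethyl-1-oxaspiro[2.5]octane-2-carboxylate, epimers at the two pyran centres | COC(=O)[C@H]1O[C@@]12[C@](C)(C(=O)c3ccoc3)CC[C@H]([C@@H](C)O[Si](C)(C)C(C)(C)C)[C@@]2(C)C(=O)CC4(O)C=CC(O[Si](C)(C)C(C)(C)C)OC4(C)C | intermediate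
30 | methyl (2S,3R,4R,5S,8R)-4-{(2E)-2-[6-(tert-butyldimethylsilyloxy)-2,2-dimethyl-2H-pyran-3(6H)-ylidene]acetyl}-5-[(1R)-1-(tert-butyldimethylsilyloxy)ethyl]-8-(furan-3-carbonyl)-4,8-dimethyl-1-oxaspiro[2.5]octane-2-carboxylate, epimers at the acetal carbon | COC(=O)[C@H]1O[C@@]12[C@](C)(C(=O)c3ccoc3)CC[C@H]([C@@H](C)O[Si](C)(C)C(C)(C)C)[C@@]2(C)C(=O)/C=C4\C=CC(O[Si](C)(C)C(C)(C)C)OC4(C)C | intermediate
31 | methyl (2S,3R,4R,5S,8R)-8-(furan-3-carbonyl)-4-{(2E)-2-[6-hydroxy-2,2-dimethyl-2H-pyran-3(6H)-ylidene]acetyl}-5-[(1R)-1-hydroxyethyl]-4,8-dimethyl-1-oxaspiro[2.5]octane-2-carboxylate, epimers at the lactol carbon | COC(=O)[C@H]1O[C@@]12[C@](C)(C(=O)c3ccoc3)CC[C@H]([C@@H](C)O)[C@@]2(C)C(=O)/C=C4\C=CC(O)OC4(C)C | intermediate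
32 | methyl (2S,3R,4R,5S,8R)-4-[(2E)-2-(2,2-dimethyl-6-oxo-2H-pyran-3(6H)-ylidene)acetyl]-8-(furan-3-carbonyl)-5-[(1R)-1-hydroxyethyl]-4,8-dimethyl-1-oxaspiro[2.5]octane-2-carboxylate | COC(=O)[C@H]1O[C@@]12[C@](C)(C(=O)c1ccoc1)CC[C@H]([C@@H](C)O)[C@@]2(C)C(=O)/C=C1\C=CC(=O)OC1(C)C | target

## Step count and least certain steps

Total step count: 21 (19 on the main line, 2 for fragment 27). Longest linear sequence: 19 steps (steps 1–15 and 18–21).

**Step 2 (key step).** The most likely failure is loss of material to intermolecular alkylation or to base-induced loss of HCl before the dienolate closes, because the closing transition state is a boat and the base is strong.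
Fallback: from 2, silylation under equilibrating conditions (Me3SiCl, NaI, Et3N, MeCN) should give the linear dienol ether {[(5R)-5-(3-chloroprop-1-en-2-yl)-2-methylcyclohexa-1,3-dien-1-yl]oxy}trimethylsilane F1. ZnCl2 (cat.) in CH2Cl2 then activates the allylic chloride, and the neutral dienol ether closes at the same α-carbon without strong base. This returns to the route at 4.

**Step 13 (Darzens).** The ketone lies between two quaternary carbons. The addition may not proceed because the aldol equilibrium lies on the side of the ketone, the chloroacetate enolate may self-condense first, and the facial choice or the orientation of the ester may be poor if the ring does not react through the assumed chair.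
Fallback: from 20, a Reformatsky addition (Zn, BrCH2CO2Me, THF) separates C–C bond formation from ring closure and should give the β-hydroxy ester methyl 2-{3-[(1R)-1-(tert-butyldimethylsilyloxy)ethyl]-6-[furan-3-yl(triethylsilyloxy)methyl]-1-hydroxy-2,6-dimethyl-2-[1-(triethylsilyloxy)ethyl]cyclohexyl}acetate F5 by the same axial attack. Its alkoxide–enolate dianion (2 equiv LiN(i-Pr)2, THF, −78 °C) is iodinated with I2, and the α-iodo alkoxide closes to the epoxide. This returns to the route at 22; the configuration at the epoxide CH would have to be checked.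

**Step 7 (methylation).** Facial selectivity may be poor, because the vinylic methyl of the alkene bridge lies near C3 and could offset the usual preference for the alkene face. Loss of silanolate from the β-silyloxy enolate is a second risk.
Fallback: from 6, the order of the two bond formations is inverted. Methylation (LiN(i-Pr)2, MeI) gives (1S,4S)-1,3,5-trimethylbicyclo[2.2.2]oct-5-en-2-one F3. Its enolate adds to acetaldehyde on whichever face electrophiles prefer and gives (1S,3S,4R)-3-(1-hydroxyethyl)-1,3,5-trimethylbicyclo[2.2.2]oct-5-en-2-one F4 if that face is the ethano face. Silylation (Et3SiCl, imidazole) returns to the route at 11.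

**Step 3 (isomerisation).** The dienone 5 may lose ketene by retro-Diels–Alder fragmentation at the temperature the isomerisation needs, or the isomerisation may stall.
Fallback: from 4, the order is reversed so that no bicyclooctadienone is formed. Diimide (KO2CN=NCO2K, AcOH, MeOH, rt) should reduce the strained ring alkene first and give (1S,4S)-1-methyl-5-methylidenebicyclo[2.2.2]octan-2-one F2. This can then be isomerised without thermal risk (TsOH cat., benzene, reflux, or RhCl3·3H2O, EtOH, reflux), which returns to the route at 6.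

**Step 18 (aldol).** Addition of a ketone enolate to a ketone next to a quaternary carbon is reversible and may not go to completion. Proton transfer or conjugate addition may take over on warming.
Fallback: from 24, the bond is made with an irreversible acetylide addition.
- The enolate is trapped (LiN(i-Pr)2, PhNTf2) as the enol triflate methyl (2S,3S,4R,5S,8R)-5-[(1R)-1-(tert-butyldimethylsilyloxy)ethyl]-8-(furan-3-carbonyl)-4,8-dimethyl-4-[1-(trifluoromethylsulfonyloxy)ethenyl]-1-oxaspiro[2.5]octane-2-carboxylate F6.
- Elimination with LiN(i-Pr)2 gives the alkyne methyl (2S,3S,4S,5S,8R)-5-[(1R)-1-(tert-butyldimethylsilyloxy)ethyl]-4-ethynyl-8-(furan-3-carbonyl)-4,8-dimethyl-1-oxaspiro[2.5]octane-2-carboxylate F7.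
- Deprotonation (LiN(SiMe3)2, −78 °C) and addition to 27 give the propargylic alcohol methyl (2S,3S,4S,5S,8R)-4-{[6-(tert-butyldimethylsilyloxy)-3-hydroxy-2,2-dimethyl-3,6-dihydro-2H-pyran-3-yl]ethynyl}-5-[(1R)-1-(tert-butyldimethylsilyloxy)ethyl]-8-(furan-3-carbonyl)-4,8-dimethyl-1-oxaspiro[2.5]octane-2-carboxylate F8.
- A Meyer–Schuster rearrangement (Ph3PAuNTf2 cat., MeOH additive, toluene, rt) turns F8 into the E enone and returns to the route at 30.

## Further compounds

F1 | step 2 | {[(5R)-5-(3-chloroprop-1-en-2-yl)-2-methylcyclohexa-1,3-dien-1-yl]oxy}trimethylsilane | C[Si](C)(C)OC1=C(C)C=C[C@@H](C1)C(CCl)=C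
F2 | step 3 | (1S,4S)-1-methyl-5-methylidenebicyclo[2.2.2]octan-2-one | O=C1C[C@@H]2CC[C@@]1(C)CC2=C
F3 | step 7 | (1S,4S)-1,3,5-trimethylbicyclo[2.2.2]oct-5-en-2-one, epimers at C3 | O=C1C(C)[C@@H]2CC[C@@]1(C)C=C2C
F4 | step 7 | (1S,3S,4R)-3-(1-hydroxyethyl)-1,3,5-trimethylbicyclo[2.2.2]oct-5-en-2-one, epimers at the carbinol carbon | O=C1[C@](C)(C(C)O)[C@@H]2CC[C@@]1(C)C=C2C
F5 | step 13 | methyl 2-{3-[(1R)-1-(tert-butyldimethylsilyloxy)ethyl]-6-[furan-3-yl(triethylsilyloxy)methyl]-1-hydroxy-2,6-dimethyl-2-[1-(triethylsilyloxy)ethyl]cyclohexyl}acetate, ring configuration as in 20, hydroxyl on the face of the methyl on the silyloxyethyl-bearing carbon | COC(=O)C[C@@]1(O)[C@](C)(C(O[Si](CC)(CC)CC)c2ccoc2)CC[C@H]([C@@H](C)O[Si](C)(C)C(C)(C)C)[C@@]1(C)C(C)O[Si](CC)(CC)CC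
F6 | step 18 | methyl (2S,3S,4R,5S,8R)-5-[(1R)-1-(tert-butyldimethylsilyloxy)ethyl]-8-(furan-3-carbonyl)-4,8-dimethyl-4-[1-(trifluoromethylsulfonyloxy)ethenyl]-1-oxaspiro[2.5]octane-2-carboxylate | COC(=O)[C@H]1O[C@@]12[C@](C)(C(=O)c3ccoc3)CC[C@H]([C@@H](C)O[Si](C)(C)C(C)(C)C)[C@@]2(C)C(=C)OS(=O)(=O)C(F)(F)F
F7 | step 18 | methyl (2S,3S,4S,5S,8R)-5-[(1R)-1-(tert-butyldimethylsilyloxy)ethyl]-4-ethynyl-8-(furan-3-carbonyl)-4,8-dimethyl-1-oxaspiro[2.5]octane-2-carboxylate | COC(=O)[C@H]1O[C@@]12[C@](C)(C(=O)c3ccoc3)CC[C@H]([C@@H](C)O[Si](C)(C)C(C)(C)C)[C@@]2(C)C#C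
F8 | step 18 | methyl (2S,3S,4S,5S,8R)-4-{[6-(tert-butyldimethylsilyloxy)-3-hydroxy-2,2-dimethyl-3,6-dihydro-2H-pyran-3-yl]ethynyl}-5-[(1R)-1-(tert-butyldimethylsilyloxy)ethyl]-8-(furan-3-carbonyl)-4,8-dimethyl-1-oxaspiro[2.5]octane-2-carboxylate, epimers at the two pyran centres | COC(=O)[C@H]1O[C@@]12[C@](C)(C(=O)c3ccoc3)CC[C@H]([C@@H](C)O[Si](C)(C)C(C)(C)C)[C@@]2(C)C#CC4(O)C=CC(O[Si](C)(C)C(C)(C)C)OC4(C)C
A1 | alternative 1 | methyl 3-[(1R)-1-(tert-butyldimethylsilyloxy)ethyl]-2-[3-(4-methoxybenzyloxy)prop-1-yn-1-yl]-2,6-dimethyl-7-(triisopropylsilyloxy)hept-6-enoate, single diastereomer at C2 and C3 | COc1ccc(COCC#C[C@](C)(C(=O)OC)[C@H](CCC(C)=CO[Si](C(C)C)(C(C)C)C(C)C)[C@@H](C)O[Si](C)(C)C(C)(C)C)cc1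
A2 | alternative 1 | methyl 6-[(1R)-1-(tert-butyldimethylsilyloxy)ethyl]-3-formyl-2-[2-(4-methoxybenzyloxy)ethylidene]-1,3-dimethylcyclohexane-1-carboxylate, CH2OPMB on the side of the formyl-bearing carbon | COc1ccc(COC/C=C2\[C@](C)(C=O)CC[C@H]([C@@H](C)O[Si](C)(C)C(C)(C)C)[C@@]2(C)C(=O)OC)cc1
A3 | alternative 2 | 2-(tert-butyldimethylsilyloxy)-1,3-dimethylcyclohexa-1,3-diene | CC1=C(O[Si](C)(C)C(C)(C)C)C(C)=CCC1
A4 | alternative 2 | (3R)-4,4-dimethyl-2-oxooxolan-3-yl 2-methylbuta-2,3-dienoate | C=C=C(C)C(=O)O[C@H]1C(=O)OCC1(C)C
A5 | alternative 2 | (3R)-4,4-dimethyl-2-oxooxolan-3-yl 6-(tert-butyldimethylsilyloxy)-1,3,5-trimethyl-2-methylidenebicyclo[2.2.2]oct-5-ene-3-carboxylate, single stereoisomer | C=C1[C@@]2(C)CC[C@H](C(C)=C2O[Si](C)(C)C(C)(C)C)[C@@]1(C)C(=O)O[C@H]1C(=O)OCC1(C)C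
A6 | alternative 3 | methyl 2-methyl-6-[(2S,3R)-3-methyloxiran-2-yl]-3-oxohexanoate | COC(=O)C(C)C(=O)CCC[C@@H]1O[C@@H]1C
A7 | alternative 3 | methyl (1R,2S)-2-[(1R)-1-hydroxyethyl]-1-methyl-6-oxocyclohexane-1-carboxylate | O=C1CCC[C@H]([C@@H](C)O)[C@@]1(C)C(=O)OC
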